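**Strategy.** The cyclopentene ring is numbered C1(OAc)–C2(OH)(acyl)–C3(OAc)–C4=C5. Everything rests on cutting both allylic bonds, C3–C4 and C5–C1. A two-directional double Stille acylation stitches a cis-1,2-distannylethene (the C4=C5 unit) onto both acid chloride ends of a 2,2-disubstituted malonyl dichloride (C1–C2–C3), forming both bonds and the five-membered ring in one operation. The step exploits the mirror symmetry of the ring, in which the cis C4=C5 alkene lies between two equivalent oxygenated carbons on quaternary C2. The precursor is acyclic: an acetonide-masked hydroxy ketone on a malonyl core. Luche reduction of the resulting spiro enedione then sets the cis diol.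

Key step: step 7

Remark: the target is meso (both acetoxy groups cis to the undecanoyl group and trans to the tertiary hydroxyl), so every chiral intermediate is racemic and is drawn as one enantiomer.

Step 1
Reactants: 1 undecanal; 2 diethyl malonate
Product: 3 diethyl 2-undecylidenepropanedioate
Conditions: TiCl4 (2 equiv), pyridine (4 equiv), THF, 0 °C to rt
Reagents that add atoms: none
Why: Knoevenagel condensation in the Lehnert variant, in which TiCl4/pyridine activates the enolisable aliphatic aldehyde at 0 °C so that self-aldol and deconjugation of the alkylidene malonate should be avoided.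

Step 2
Reactants: 3 diethyl 2-undecylidenepropanedioate
Product: 4 diethyl 2-hydroxy-2-(1-hydroxyundecyl)propanedioate (racemic)
Conditions: OsO4 (2 mol %), NMO (1.5 equiv), citric acid (1 equiv), t-BuOH/H2O 1:1, rt
Reagents that add atoms: N-methylmorpholine N-oxide, C[N+]1([O-])CCOCC1; water, O
Why: Osmium-catalysed syn-dihydroxylation (Upjohn conditions with citric acid, which keeps the catalytic cycle turning for electron-poor alkenes) should give the diol and sets the side-chain carbinol as a racemate, a centre that is erased in step 11.

Step 3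
Reactants: 4 diethyl 2-hydroxy-2-(1-hydroxyundecyl)propanedioate
Product: 5 diethyl 5-decyl-2,2-dimethyl-1,3-dioxolane-4,4-dicarboxylate
Conditions: 2,2-dimethoxypropane, p-TsOH·H2O (cat.), acetone, rt
Reagents that add atoms: 2,2-dimethoxypropane, COC(C)(C)OC
Why: Acid-catalysed transketalisation closes the five-membered acetonide, which protects the tertiary hydroxyl for the acid chloride stage and masks the future ketone as a carbinol.

Step 4
Reactants: 5 diethyl 5-decyl-2,2-dimethyl-1,3-dioxolane-4,4-dicarboxylate
Product: 6 5-decyl-2,2-dimethyl-1,3-dioxolane-4,4-dicarboxylic acid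
Conditions: LiOH·H2O (6 equiv), THF/MeOH/H2O, 50 °C; then cold 1 M HCl to pH 3, EtOAc extraction
Reagents that add atoms: lithium hydroxide, [Li+].[OH-]
Why: Ester saponification of the non-enolisable gem-diester; the acetonide is stable to base and should survive the brief cold acidification, and the disubstituted malonic acid should not decarboxylate at or below room temperature.

Step 5
Reactants: 6 5-decyl-2,2-dimethyl-1,3-dioxolane-4,4-dicarboxylic acid
Product: 7 5-decyl-2,2-dimethyl-1,3-dioxolane-4,4-dicarbonyl dichloride (used crude)
Conditions: 1-chloro-N,N,2-trimethylprop-1-en-1-amine (2.4 equiv), CH2Cl2, 0 °C to rt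
Reagents that add atoms: 1-chloro-N,N,2-trimethylprop-1-en-1-amine (Ghosez reagent), CC(C)=C(Cl)N(C)C
Why: The Ghosez α-chloroenamine converts carboxylic acids into acid chlorides under neutral conditions without free HCl, so the acetonide should survive.

Step 6
Reactants: 8 acetylene; 9 hexamethylditin
Product: 10 (Z)-1,2-bis(trimethylstannyl)ethene
Conditions: Pd(PPh3)4 (1 mol %), acetylene (1 atm), 1,4-dioxane, 60 °C
Reagents that add atoms: none
Why: Palladium-catalysed syn-distannation of an alkyne (oxidative addition of Sn–Sn to zerovalent palladium, insertion, reductive elimination) delivers both tin groups to the same face and so fixes the Z geometry.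

Step 7
Reactants: 7 5-decyl-2,2-dimethyl-1,3-dioxolane-4,4-dicarbonyl dichloride; 10 (Z)-1,2-bis(trimethylstannyl)ethene
Product: 12 4-decyl-2,2-dimethyl-1,3-dioxaspiro[4.4]non-7-ene-6,9-dione, via stannylvinyl ketone acid chloride 11 (not isolated)
Conditions: Pd2(dba)3 (2.5 mol %), tri(2-furyl)phosphine (10 mol %), toluene, 0.01 M, slow addition of 7 and 10, 60 °C
Reagents that add atoms: none
Why: Zerovalent palladium inserts into one C–Cl bond of 7, the acylpalladium chloride (divalent palladium) transmetallates with one vinyl–tin bond of 10 and reductive elimination gives stannyl enone 11; a second oxidative addition at the remaining acid chloride is followed by intramolecular transmetallation and reductive elimination, so that both alkene–carbonyl bonds are made in one flask. The closest known reaction types are the Stille ketone synthesis from acid chlorides and vinylstannanes and the double Stille stitching of cis-1,2-distannylethenes onto bis-electrophiles. The cyclopentenedione ring is closed by C(acyl)–C(vinyl) reductive elimination from a six-membered acyl(vinyl)palladacycle, a formal (3+2) annulation. No stereocentre is created, because the spiro carbon carries two identical acyl arms, and the Z geometry of 10 is carried through with retention. The step needs ring closure to beat oligomerisation and decarbonylation, which the cis placement of the second tin, the gem-disubstituted (Thorpe–Ingold) malonyl carbon, the lack of α-hydrogens (no ketene) and high dilution with slow addition should secure.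

Step 8
Reactants: 12 4-decyl-2,2-dimethyl-1,3-dioxaspiro[4.4]non-7-ene-6,9-dione
Product: 14 4-decyl-2,2-dimethyl-1,3-dioxaspiro[4.4]non-7-ene-6,9-diol (hydroxyls cis to each other and to C4 and trans to O1), via hydroxy enone 13 (not isolated)
Conditions: NaBH4 (2.5 equiv), CeCl3·7H2O (2.5 equiv), MeOH, −78 to −40 °C
Reagents that add atoms: none
Why: Luche 1,2-reduction: hydride should approach each carbonyl from the face of the small dioxolane oxygen O1 (away from C4 and its decyl chain, the face also favoured by cerium chelation of the α-alkoxy ketone), and in hydroxy enone 13 the new oxygen function reinforces attack anti to itself (cis-1,4 preference of 4-oxycyclopentenones), so both carbinols should end cis to each other and trans to O1.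

Step 9
Reactants: 14 4-decyl-2,2-dimethyl-1,3-dioxaspiro[4.4]non-7-ene-6,9-diol
Product: 15 4-decyl-2,2-dimethyl-1,3-dioxaspiro[4.4]non-7-ene-6,9-diyl diacetate
Conditions: Ac2O (4 equiv), pyridine, DMAP (cat.), CH2Cl2, rt
Reagents that add atoms: acetic anhydride, CC(=O)OC(C)=O
Why: DMAP-catalysed acylation of the two secondary allylic alcohols, with no stereocentre touched.

Step 10
Reactants: 15 4-decyl-2,2-dimethyl-1,3-dioxaspiro[4.4]non-7-ene-6,9-diyl diacetate
Product: 16 2-hydroxy-2-(1-hydroxyundecyl)cyclopent-4-ene-1,3-diyl diacetate (acetoxy groups cis to each other and to the hydroxyundecyl group, trans to the tertiary hydroxyl)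
Conditions: AcOH/H2O 4:1, 50 °C
Reagents that add atoms: none
Why: Mild acid hydrolysis of the acetonide; acetates are stable to aqueous acetic acid and the tertiary hydroxyl is trans to both acetoxy groups, which disfavours acyl migration to it.

Step 11
Reactants: 16 2-hydroxy-2-(1-hydroxyundecyl)cyclopent-4-ene-1,3-diyl diacetate
Product: 17 (1R,2r,3S)-2-hydroxy-2-undecanoylcyclopent-4-ene-1,3-diyl diacetate (meso target)
Conditions: IBX (1.5 equiv), DMSO, rt
Reagents that add atoms: none
Why: IBX oxidises the secondary alcohol of a 1,2-diol to the α-hydroxy ketone without C–C cleavage and leaves the tertiary alcohol untouched; removal of the side-chain stereocentre makes the product the meso target.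

**Compound list**

1 | undecanal | CCCCCCCCCCC=O | starting material
2 | diethyl malonate | CCOC(=O)CC(=O)OCC | starting material
3 | diethyl 2-undecylidenepropanedioate | CCCCCCCCCCC=C(C(=O)OCC)C(=O)OCC | intermediate
4 | diethyl 2-hydroxy-2-(1-hydroxyundecyl)propanedioate (racemic) | CCCCCCCCCC[C@H](O)C(O)(C(=O)OCC)C(=O)OCC | intermediate
5 | diethyl 5-decyl-2,2-dimethyl-1,3-dioxolane-4,4-dicarboxylate (racemic) | CCCCCCCCCC[C@H]1C(OC(C)(C)O1)(C(=O)OCC)C(=O)OCC | intermediate
6 | 5-decyl-2,2-dimethyl-1,3-dioxolane-4,4-dicarboxylic acid (racemic) | CCCCCCCCCC[C@H]1C(OC(C)(C)O1)(C(=O)O)C(=O)O | intermediate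
7 | 5-decyl-2,2-dimethyl-1,3-dioxolane-4,4-dicarbonyl dichloride (racemic) | CCCCCCCCCC[C@H]1C(OC(C)(C)O1)(C(=O)Cl)C(=O)Cl | intermediate
8 | acetylene | C#C | starting material
9 | hexamethylditin | C[Sn](C)(C)[Sn](C)(C)C | starting material
10 | (Z)-1,2-bis(trimethylstannyl)ethene | C[Sn](C)(C)/C=C\[Sn](C)(C)C | intermediate
11 | 5-decyl-2,2-dimethyl-4-[(Z)-3-(trimethylstannyl)prop-2-enoyl]-1,3-dioxolane-4-carbonyl chloride (both diastereomers at C4) | CCCCCCCCCC[C@H]1C(OC(C)(C)O1)(C(=O)Cl)C(=O)/C=C\[Sn](C)(C)C | intermediate (not isolated)
12 | 4-decyl-2,2-dimethyl-1,3-dioxaspiro[4.4]non-7-ene-6,9-dione (racemic) | CCCCCCCCCC[C@H]2C1(OC(C)(C)O2)C(=O)C=CC1=O | intermediate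
13 | 4-decyl-9-hydroxy-2,2-dimethyl-1,3-dioxaspiro[4.4]non-7-en-6-one, hydroxyl trans to O1 (either carbonyl may be reduced first; one regioisomer drawn) | CCCCCCCCCC[C@H]2[C@@]1(OC(C)(C)O2)[C@@H](O)C=CC1=O | intermediate (not isolated)
14 | 4-decyl-2,2-dimethyl-1,3-dioxaspiro[4.4]non-7-ene-6,9-diol, hydroxyls cis to each other and to C4, trans to O1 (racemic) | CCCCCCCCCC[C@H]2[C@@]1(OC(C)(C)O2)[C@@H](O)C=C[C@H]1O | intermediate
15 | 4-decyl-2,2-dimethyl-1,3-dioxaspiro[4.4]non-7-ene-6,9-diyl diacetate, same relative configuration (racemic) | CCCCCCCCCC[C@H]2[C@@]1(OC(C)(C)O2)[C@@H](OC(C)=O)C=C[C@H]1OC(C)=O | intermediate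
16 | 2-hydroxy-2-(1-hydroxyundecyl)cyclopent-4-ene-1,3-diyl diacetate, acetoxy groups cis to each other and trans to the tertiary hydroxyl (racemic) | CCCCCCCCCC[C@H](O)[C@@]1(O)[C@@H](OC(C)=O)C=C[C@H]1OC(C)=O | intermediate
17 | (1R,2r,3S)-2-hydroxy-2-undecanoylcyclopent-4-ene-1,3-diyl diacetate (meso) | CCCCCCCCCCC(=O)[C@@]1(O)[C@@H](OC(C)=O)C=C[C@H]1OC(C)=O | target

Total steps: 11. Longest linear sequence: 10 steps (steps 1–5 and 7–11).

**Steps most likely to fail**

Step 7. Decarbonylation of the hindered α-alkoxy acylpalladium, protodestannylation, or oligomerisation may outrun ring closure. The same two bonds can still be made in one operation by enolate chemistry. Starting from 7, the dilithium dianion of diethyl succinate (LiN(iPr)2, THF, −78 °C) is acylated twice to give diethyl 4-decyl-2,2-dimethyl-6,9-dioxo-1,3-dioxaspiro[4.4]nonane-7,8-dicarboxylate F1 (double Claisen-type C-acylation). Krapcho dealkoxycarbonylation (NaCl, wet DMSO, 150 °C) should then give 4-decyl-2,2-dimethyl-1,3-dioxaspiro[4.4]nonane-6,9-dione F2. IBX dehydrogenation (DMSO/fluorobenzene, 70 °C) introduces the ring alkene and returns to the route at 12.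

Step 8. Hydride may be delivered mainly anti to O1, facial selectivity may be poor, or conjugate reduction of the enedione may compete.

Step 10. During hydrolysis an acetyl group may migrate from a ring oxygen to the freed side-chain hydroxyl, or the allylic acetates may ionise. The order is then changed so that no ester is present while the side-chain alcohol is free. Starting from 14, the acetonide is hydrolysed first (AcOH/H2O, 50 °C) to give 2-(1-hydroxyundecyl)cyclopent-4-ene-1,2,3-triol F3. The only vicinal diol is activated as its dibutylstannylene acetal (Bu2SnO, MeOH, reflux) and oxidised at the secondary carbinol with NBS (CHCl3, rt) to give 1-(1,2,5-trihydroxycyclopent-3-en-1-yl)undecan-1-one F4. Ac2O/pyridine without DMAP should then acylate only the two secondary allylic hydroxyls and give the target 17.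

**Further compounds**

F1 | step 7 | diethyl 4-decyl-2,2-dimethyl-6,9-dioxo-1,3-dioxaspiro[4.4]nonane-7,8-dicarboxylate | CCCCCCCCCC[C@H]2C1(OC(C)(C)O2)C(=O)C(C(=O)OCC)C(C(=O)OCC)C1=O
F2 | step 7 | 4-decyl-2,2-dimethyl-1,3-dioxaspiro[4.4]nonane-6,9-dione | CCCCCCCCCC[C@H]2C1(OC(C)(C)O2)C(=O)CCC1=O
F3 | step 10 | 2-(1-hydroxyundecyl)cyclopent-4-ene-1,2,3-triol | CCCCCCCCCC[C@H](O)[C@@]1(O)[C@@H](O)C=C[C@H]1O
F4 | step 10 | 1-(1,2,5-trihydroxycyclopent-3-en-1-yl)undecan-1-one | CCCCCCCCCCC(=O)[C@@]1(O)[C@@H](O)C=C[C@H]1O
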